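## Retrosynthetic overview
1. Last ring, the benzofuran C2–O bond: from an unprotected (E)-2,4-dihydroxy-3-geranylstilbene, closed by two-electron oxidation in the final step (the oxyresveratrol → moracin logic).
2. Stilbene C=C: from 3-geranyl-2,4-dihydroxybenzaldehyde and a chiral (dihydrobenzofuran-4-yl)acetic acid, joined by condensation–decarboxylation without protecting groups.
3. First ring, the dihydrofuran C–O bond: from the (S)-epoxide of an o-prenylresorcinol, opened 5-exo by the phenoxide with inversion to give (R). This is done before any geranyl alkene is in the molecule.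
4. Both isoprenoid chains: from prenyltransferase-like direct C-alkylations of 2,4-dihydroxybenzaldehyde and methyl 3,5-dihydroxyphenylacetate.
5. Ring order: dihydrofuran (step 4), then benzofuran (step 6).

Assumption: the stereocentre in the given SMILES is (R), and the enantiomeric Shi ketone (L-fructose series, derived from L-sorbose) is bought as a catalyst.

## Route

Step 1
Reactants: 1 2,4-dihydroxybenzaldehyde; 2 geranyl bromide [(2E)-1-bromo-3,7-dimethylocta-2,6-diene]
Product: 3 3-[(2E)-3,7-dimethylocta-2,6-dien-1-yl]-2,4-dihydroxybenzaldehyde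
Conditions: KOH (1.1 equiv), MeOH, 0 °C → rt, 16 h
Reagents that add atoms: none
Why: Ambident-phenoxide C-alkylation, in which the hydrogen-bonded phenoxide in protic solvent reacts through C3 (the carbon between the two oxygens) by SN2 at the primary allylic bromide, so the E-alkene is kept and the 4-O-geranyl ether is the separable by-product.

Step 2
Reactants: 4 methyl 2-(3,5-dihydroxyphenyl)acetate; 5 2-methylbut-3-en-2-ol
Product: 6 methyl 2-[3,5-dihydroxy-2-(3-methylbut-2-en-1-yl)phenyl]acetate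
Conditions: BF3·OEt2 (30 mol %), 1,4-dioxane, rt, 2 h; chromatography
Reagents that add atoms: none
Why: Friedel–Crafts prenylation, in which the dimethylallyl cation reacts at its primary terminus with C2/C6 (para to one OH, ortho to the other, statistically doubled), while C4 between two BF3-complexed OH groups is more hindered; the C4 isomer and bis-adducts are removed and no stereocentre forms.

Step 3
Reactants: 6 methyl 2-[3,5-dihydroxy-2-(3-methylbut-2-en-1-yl)phenyl]acetate
Product: 7 methyl 2-[3,5-bis(tert-butyldimethylsilyloxy)-2-(3-methylbut-2-en-1-yl)phenyl]acetate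
Conditions: TBSCl (2.4 equiv), imidazole (5 equiv), DMF, rt
Reagents that add atoms: tert-butyldimethylsilyl chloride, CC(C)(C)[Si](C)(C)Cl
Why: Standard Corey silylation masks both phenols, so that the dioxirane and Oxone at pH 10 meet only the trisubstituted alkene.

Step 4
Reactants: 7 methyl 2-[3,5-bis(tert-butyldimethylsilyloxy)-2-(3-methylbut-2-en-1-yl)phenyl]acetate
Product: 9 2-[(2R)-6-hydroxy-2-(2-hydroxypropan-2-yl)-2,3-dihydro-1-benzofuran-4-yl]acetic acid, via (S)-epoxide 8 (not isolated)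
Conditions: ent-Shi ketone (1,2:4,5-di-O-isopropylidene-β-L-erythro-2,3-hexodiulo-2,6-pyranose, 30 mol %), Oxone, K2CO3, Bu4NHSO4 (cat.), MeCN–DMM/aq. Na2B4O7–Na2EDTA buffer, 0 °C, 3 h; trace oxidant destroyed with a little Na2SO3; then 2 M NaOH, MeOH, rt, same flask; 1 M HCl to pH 3 at 0 °C; one recrystallisation to raise ee
Reagents that add atoms: Oxone (potassium peroxymonosulfate), [K+].[O-]S(=O)(=O)OO; water (delivered as aq. NaOH), O
Why: Shi asymmetric epoxidation through the spiro transition state, where the L-series ketone gives the (S)-epoxide (about 90% ee expected, as for related o-silyloxy prenylarenes); hydroxide then removes the aryl silyl ethers and the ester, and the ortho phenoxide opens the epoxide 5-exo-tet at the secondary carbon with clean inversion, which sets (R).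

Step 5
Reactants: 3 3-[(2E)-3,7-dimethylocta-2,6-dien-1-yl]-2,4-dihydroxybenzaldehyde; 9 2-[(2R)-6-hydroxy-2-(2-hydroxypropan-2-yl)-2,3-dihydro-1-benzofuran-4-yl]acetic acid
Product: 11 4-{(E)-2-[(2R)-6-hydroxy-2-(2-hydroxypropan-2-yl)-2,3-dihydro-1-benzofuran-4-yl]ethenyl}-2-[(2E)-3,7-dimethylocta-2,6-dien-1-yl]benzene-1,3-diol, via alpha-arylcinnamic acid 10 (not isolated)
Conditions: piperidine, 1-methylimidazole, PEG-200, Ar, µW 160 °C, 15 min
Reagents that add atoms: none
Why: Modified Perkin (Knoevenagel–Doebner type) condensation–decarboxylation, in which the free 2- and 4-OH groups let acid 10 tautomerise to a quinone methide that is a vinylogous β-keto acid and loses CO2 to give the (E)-stilbene; the kinetic acid has its carboxyl trans to the A ring and so away from the 2-OH, and the non-epimerisable (R) centre is untouched.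

Step 6
Reactants: 11 4-{(E)-2-[(2R)-6-hydroxy-2-(2-hydroxypropan-2-yl)-2,3-dihydro-1-benzofuran-4-yl]ethenyl}-2-[(2E)-3,7-dimethylocta-2,6-dien-1-yl]benzene-1,3-diol
Product: 12 mulberrofuran X, 2-[(2R)-6-hydroxy-2-(2-hydroxypropan-2-yl)-2,3-dihydro-1-benzofuran-4-yl]-7-[(2E)-3,7-dimethylocta-2,6-dien-1-yl]-1-benzofuran-6-ol
Conditions: PhI(OAc)2 (1.05 equiv), MeCN (0.01 M), 0 °C → rt
Reagents that add atoms: none
Why: Hypervalent-iodine oxidative cyclisation of a 2-hydroxystilbene, in which I(III) takes two electrons from the conjugated dihydroxystilbene chromophore (the most oxidisable unit, while isolated trisubstituted alkenes usually survive I(III) phenol oxidations), the 2-OH captures the extended quinone-methide cation at the carbon next to the B ring, and loss of that C–H aromatises to the benzofuran while the remote (R) centre stays intact.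

## Compound list
1 | 2,4-dihydroxybenzaldehyde | O=Cc1ccc(O)cc1O | starting material
2 | geranyl bromide | CC(C)=CCC/C(C)=C/CBr | starting material
3 | 3-geranyl-2,4-dihydroxybenzaldehyde | CC(C)=CCC/C(C)=C/Cc1c(O)ccc(C=O)c1O | intermediate
4 | methyl 2-(3,5-dihydroxyphenyl)acetate | COC(=O)Cc1cc(O)cc(O)c1 | starting material
5 | 2-methylbut-3-en-2-ol | CC(C)(O)C=C | starting material
6 | methyl 2-[3,5-dihydroxy-2-prenylphenyl]acetate | COC(=O)Cc1cc(O)cc(O)c1CC=C(C)C | intermediate
7 | methyl 2-[3,5-bis(TBSO)-2-prenylphenyl]acetate | COC(=O)Cc1cc(O[Si](C)(C)C(C)(C)C)cc(O[Si](C)(C)C(C)(C)C)c1CC=C(C)C | intermediate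
8 | methyl 2-[3,5-bis(TBSO)-2-{[(2S)-3,3-dimethyloxiran-2-yl]methyl}phenyl]acetate | COC(=O)Cc1cc(O[Si](C)(C)C(C)(C)C)cc(O[Si](C)(C)C(C)(C)C)c1C[C@@H]2OC2(C)C | intermediate
9 | 2-[(2R)-6-hydroxy-2-(2-hydroxypropan-2-yl)-2,3-dihydro-1-benzofuran-4-yl]acetic acid | OC(=O)Cc1cc(O)cc2c1C[C@H](C(C)(C)O)O2 | intermediate
10 | (2E)-3-(3-geranyl-2,4-dihydroxyphenyl)-2-[(2R)-6-hydroxy-2-(2-hydroxypropan-2-yl)-2,3-dihydro-1-benzofuran-4-yl]prop-2-enoic acid | CC(C)=CCC/C(C)=C/Cc1c(O)ccc(/C=C(/C(=O)O)c2cc(O)cc3c2C[C@H](C(C)(C)O)O3)c1O | intermediate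
11 | (E)-stilbene: 2-geranyl-4-{2-[(2R)-6-hydroxy-2-(2-hydroxypropan-2-yl)-2,3-dihydro-1-benzofuran-4-yl]ethenyl}benzene-1,3-diol | CC(C)=CCC/C(C)=C/Cc1c(O)ccc(/C=C/c2cc(O)cc3c2C[C@H](C(C)(C)O)O3)c1O | intermediate
12 | mulberrofuran X | CC(C)=CCC/C(C)=C/Cc1c(O)ccc2cc(-c3cc(O)cc4c3C[C@H](C(C)(C)O)O4)oc12 | target

Total step count: 6. Longest linear sequence: 5 (steps 2, 3, 4, 5, 6).

## Steps most likely to fail

**Step 6.**
- Risks: the cation can lose a proton from the geranyl CH2 and go through an o-quinone methide to a 2H-chromene. The free phenols of the product can be over-oxidised. Intermolecular coupling can also compete.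
- Fallback: it sets out from 1, 2 and 9, comes back at 12, and moves the oxidation ahead of the geranyl chain. Iodinate 1 between the two oxygens (I2, NaHCO3, H2O, 0 °C) to 2,4-dihydroxy-3-iodobenzaldehyde F1. Condense F1 with 9 under the step 5 conditions to 2-iodo-4-{(E)-2-[(2R)-6-hydroxy-2-(2-hydroxypropan-2-yl)-2,3-dihydro-1-benzofuran-4-yl]ethenyl}benzene-1,3-diol F2. Close the furan with PhI(OAc)2, now with no isoprenoid alkene present, to 2-[(2R)-6-hydroxy-2-(2-hydroxypropan-2-yl)-2,3-dihydro-1-benzofuran-4-yl]-7-iodo-1-benzofuran-6-ol F3. Attach the chain last by Stille coupling (Pd2(dba)3, AsPh3, DMF, 60 °C) with tributyl(geranyl)stannane F4, made from 2 and Bu3SnLi, which gives 12.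

**Step 5.**
- Risks: acid 10 can isomerise and lactonise onto the 2-OH to give the 3-arylcoumarin. The ortho-substituted acid 9 may also condense slowly.
- Fallback: it sets out from 3 and 9, comes back at 11, and makes the C–C bond as a stepwise aldol followed by fragmentation. Silylate 3 (TBSOTf, 2,6-lutidine, CH2Cl2) to 2,4-bis(tert-butyldimethylsilyloxy)-3-geranylbenzaldehyde F5. Convert 9 into its Ivanov reagent (i-PrMgCl, 4.2 equiv, THF) and add F5 to obtain 3-[2,4-bis(tert-butyldimethylsilyloxy)-3-geranylphenyl]-3-hydroxy-2-[(2R)-6-hydroxy-2-(2-hydroxypropan-2-yl)-2,3-dihydro-1-benzofuran-4-yl]propanoic acid F6; its diastereomer mixture does not matter. Decarboxylative dehydration (DMF dineopentyl acetal, toluene, 80 °C, Grob-type, helped by the electron-rich β-aryl group) gives the 2,4-bis(tert-butyldimethylsilyl) ether of stilbene 11 F7. TBAF in THF then gives 11.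

**Step 2.**
- Risks: C4 attack, double prenylation, and acid-catalysed closure to the dimethylchroman can all erode the yield of the C2 isomer.
- Fallback: it sets out from 4, comes back at 7, and replaces the Friedel–Crafts step by halogen-directed cross-coupling. Silylate 4 (TBSCl, imidazole) to methyl 2-[3,5-bis(tert-butyldimethylsilyloxy)phenyl]acetate F8. Brominate with NBS in MeCN at 0 °C, where C4 is shielded by two OTBS groups, to methyl 2-[2-bromo-3,5-bis(tert-butyldimethylsilyloxy)phenyl]acetate F9. A linear-selective Negishi coupling with prenylzinc bromide (Pd(OAc)2, CPhos, THF, rt) then gives 7.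

## Further compounds
F1 | step 6 | 2,4-dihydroxy-3-iodobenzaldehyde | O=Cc1ccc(O)c(I)c1O
F2 | step 6 | 2-iodo-4-{(E)-2-[(2R)-6-hydroxy-2-(2-hydroxypropan-2-yl)-2,3-dihydro-1-benzofuran-4-yl]ethenyl}benzene-1,3-diol | Oc1ccc(/C=C/c2cc(O)cc3c2C[C@H](C(C)(C)O)O3)c(O)c1I
F3 | step 6 | 2-[(2R)-6-hydroxy-2-(2-hydroxypropan-2-yl)-2,3-dihydro-1-benzofuran-4-yl]-7-iodo-1-benzofuran-6-ol | Oc1ccc2cc(-c3cc(O)cc4c3C[C@H](C(C)(C)O)O4)oc2c1I
F4 | step 6 | tributyl(geranyl)stannane | CC(C)=CCC/C(C)=C/C[Sn](CCCC)(CCCC)CCCC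
F5 | step 5 | 2,4-bis(tert-butyldimethylsilyloxy)-3-geranylbenzaldehyde | CC(C)=CCC/C(C)=C/Cc1c(O[Si](C)(C)C(C)(C)C)ccc(C=O)c1O[Si](C)(C)C(C)(C)C
F6 | step 5 | 3-[2,4-bis(tert-butyldimethylsilyloxy)-3-geranylphenyl]-3-hydroxy-2-[(2R)-6-hydroxy-2-(2-hydroxypropan-2-yl)-2,3-dihydro-1-benzofuran-4-yl]propanoic acid | CC(C)=CCC/C(C)=C/Cc1c(O[Si](C)(C)C(C)(C)C)ccc(C(O)C(C(=O)O)c2cc(O)cc3c2C[C@H](C(C)(C)O)O3)c1O[Si](C)(C)C(C)(C)C
F7 | step 5 | 2,4-bis(tert-butyldimethylsilyl) ether of stilbene 11 | CC(C)=CCC/C(C)=C/Cc1c(O[Si](C)(C)C(C)(C)C)ccc(/C=C/c2cc(O)cc3c2C[C@H](C(C)(C)O)O3)c1O[Si](C)(C)C(C)(C)C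
F8 | step 2 | methyl 2-[3,5-bis(tert-butyldimethylsilyloxy)phenyl]acetate | COC(=O)Cc1cc(O[Si](C)(C)C(C)(C)C)cc(O[Si](C)(C)C(C)(C)C)c1
F9 | step 2 | methyl 2-[2-bromo-3,5-bis(tert-butyldimethylsilyloxy)phenyl]acetate | COC(=O)Cc1cc(O[Si](C)(C)C(C)(C)C)cc(O[Si](C)(C)C(C)(C)C)c1Br
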